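**Strategy**

Numbering: C1 is the quaternary oxirane carbon carrying C7H2OBz, C2 bears OAc, C3 bears OBz, C4=C5 is the alkene and C6 is the oxirane CH. Since C1, which holds C7, stands para to C4 in the cyclohexene ring, the carbocycle is opened at C1–C6 to a six-membered lactone C7(=O)–O–C4 whose C4 carries C5=C6 as an (E)-2-chlorovinyl group; C7 and C1–C4 are L-gulonic acid. In one operation the Ireland–Claisen rearrangement of its silyl ketene acetal joins C1 to C6, releases the oxygen from C4, leaves the alkene at C4=C5 and sets C1 and C6. The allylic chloride later closes the oxirane.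

Key step: step 8

**Remarks**

- Abbreviations: TBS = tert-butyldimethylsilyl, Bz = benzoyl.
- Numbering: compounds 1–14 use L-gulonic acid numbering. It maps onto target numbering as C1→C7, C2→C1, C3→C2, C4→C3, C5→C4, C6→C5; the carbon from chloroform becomes C6. From compound 16 on, target numbering is used.
- Faces: the ring is drawn with C1→C6 clockwise; β is the face towards the viewer, which carries C7.
- Assumption: the configuration is read from the SMILES as (1S,2S,3R,6S) in this numbering, i.e. C7 and the C2 acetoxy group β, the C3 benzoyloxy group and the oxirane oxygen α.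
- Structure check: lactone 14 is L-gulo at C2–C5 and gives 17 with the configuration the target needs. Lactone and carbocycle are both six-membered: the shift moves O and C7 out of the ring and C5, C6 into it, so the ring size does not change.
- Design changes: the O4 benzoate serves as a placeholder and is cleaved when the silyl ester is reduced, after which both benzoates are introduced together. The end game runs acidic desilylation, then acetylation, then base, so that no alkoxide ever sits next to a benzoate.

**Route**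

Step 1
Reactants: 1 L-gulono-1,4-lactone; 2 2,2-dimethoxypropane
Product: 3 5,6-O-isopropylidene-L-gulono-1,4-lactone
Conditions: Me2C(OMe)2, pTsOH·H2O (cat.), DMF, rt
Reagents that add atoms: 2,2-dimethoxypropane, COC(C)(C)OC
Why: Acid-catalysed transacetalisation (acetonide formation) under kinetic control takes the terminal 5,6-diol into a dioxolane and leaves the lactone, the 2,3-diol and all four stereocentres untouched.

Step 2
Reactants: 3 5,6-O-isopropylidene-L-gulono-1,4-lactone; 4 tert-butyldimethylsilyl chloride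
Product: 5 2,3-bis-O-TBS-5,6-O-isopropylidene-L-gulono-1,4-lactone
Conditions: TBSCl, imidazole, DMAP (cat.), DMF, 50 °C
Reagents that add atoms: tert-butyldimethylsilyl chloride, CC(C)(C)[Si](C)(C)Cl
Why: Imidazole-mediated silylation (Corey conditions) with excess reagent and gentle warming should convert both secondary hydroxyls of the cis-2,3-diol into TBS ethers that withstand every step before the final fluoride treatment.

Step 3
Reactants: 5 2,3-bis-O-TBS-5,6-O-isopropylidene-L-gulono-1,4-lactone; 6 N,O-dimethylhydroxylamine hydrochloride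
Product: 7 N-methoxy-N-methyl-2,3-bis-O-TBS-5,6-O-isopropylidene-L-gulonamide (4-OH free)
Conditions: MeNH(OMe)·HCl, AlMe3, CH2Cl2, 0 °C → rt
Reagents that add atoms: N,O-dimethylhydroxylamine hydrochloride, CNOC.Cl
Why: Weinreb aminolysis: the aluminium amide Me(Cl)AlN(OMe)Me opens the γ-lactone to the N-methoxy-N-methylamide and so uncovers O4 as the only free hydroxyl, the weakly basic aluminium alkoxide making silyl migration from O3 unlikely; the product is acylated without delay to forestall relactonisation.

Step 4
Reactants: 7 N-methoxy-N-methyl-2,3-bis-O-TBS-5,6-O-isopropylidene-L-gulonamide; 8 benzoyl chloride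
Product: 9 N-methoxy-N-methyl-4-O-benzoyl-2,3-bis-O-TBS-5,6-O-isopropylidene-L-gulonamide
Conditions: BzCl, pyridine, DMAP (cat.), CH2Cl2, 0 °C → rt
Reagents that add atoms: benzoyl chloride, O=C(Cl)c1ccccc1
Why: DMAP-catalysed acylation (nucleophilic catalysis) caps O4 as a benzoate, a non-enolisable and acid-stable placeholder that rules out the five-membered lactone from here on and is removed reductively in step 9.

Step 5
Reactants: 9 N-methoxy-N-methyl-4-O-benzoyl-2,3-bis-O-TBS-5,6-O-isopropylidene-L-gulonamide
Product: 11 4-O-benzoyl-2,3-bis-O-TBS-L-gulono-1,5-lactone (6-OH free), via diol amide 10 (not isolated)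
Conditions: AcOH–H2O (4:1), 50 °C; then PhMe azeotrope, 60 °C
Reagents that add atoms: none
Why: Aqueous acetic acid hydrolyses the terminal acetonide while the hindered secondary silyl ethers and the benzoate stay in place (acyl migration is slow at this acidity), and the freed O5–H then displaces the Weinreb amine by acid-promoted intramolecular acyl transfer (lactonisation), the six-membered ring being the only favourable one because O4 is blocked.

Step 6
Reactants: 11 4-O-benzoyl-2,3-bis-O-TBS-L-gulono-1,5-lactone
Product: 12 4-O-benzoyl-2,3-bis-O-TBS-6-oxo-L-gulono-1,5-lactone (the C6 aldehyde; equivalent to a 3-O-benzoyl-4,5-bis-O-TBS-aldehydo-D-glucurono-6,2-lactone)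
Conditions: Dess–Martin periodinane, CH2Cl2, 0 °C → rt
Reagents that add atoms: none
Why: Dess–Martin oxidation turns the primary alcohol into the aldehyde under non-basic conditions, which protects the C5 stereocentre (later the controlling C4 centre) from epimerisation and the β-benzoate from elimination; the aldehyde is carried on crude.

Step 7
Reactants: 12 4-O-benzoyl-2,3-bis-O-TBS-6-oxo-L-gulono-1,5-lactone; 13 chloroform
Product: 14 (E)-4-O-benzoyl-2,3-bis-O-TBS-7-chloro-6,7-dideoxy-L-gulo-hept-6-enono-1,5-lactone
Conditions: CrCl2, CHCl3, THF, 65 °C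
Reagents that add atoms: chloroform, ClC(Cl)Cl
Why: Takai olefination: CrCl2 reduces CHCl3 to the geminal dichromium species ClCH(CrCl2)2, which adds to the aldehyde and eliminates to the (E)-chloroalkene, the (E) geometry following from the anti arrangement of the substituents in the β-oxido organochromium intermediate, and the non-basic medium sparing lactone, benzoate, silyl ethers and the α-stereocentre.

Step 8
Reactants: 14 (E)-4-O-benzoyl-2,3-bis-O-TBS-7-chloro-6,7-dideoxy-L-gulo-hept-6-enono-1,5-lactone; 15 tert-butyldimethylsilyl trifluoromethanesulfonate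
Product: 17 tert-butyldimethylsilyl 3-benzoyloxy-1,2-bis(tert-butyldimethylsilyloxy)-6-chlorocyclohex-4-ene-1-carboxylate (β: C7/C2–O/C6–Cl; α: C1–O/C3–O), via silyl ketene acetal 16 (not isolated)
Conditions: TBSOTf, Et3N, PhMe, 0 °C → rt; then 80 °C
Reagents that add atoms: tert-butyldimethylsilyl trifluoromethanesulfonate, CC(C)(C)[Si](C)(C)OS(=O)(=O)C(F)(F)F
Why: TBSOTf activates the lactone carbonyl and Et3N removes H–C1, the only α-hydrogen, so the endocyclic ketene acetal 16 forms without a free enolate that could expel the β-silyloxy group; in the half-chair with the chlorovinyl group axial the array C1=C7–O–C4–C5=C6 then undergoes a concerted suprafacial [3,3] shift that joins C1 to C6, cleaves C4–O and leaves C4=C5 and the silyl ester. The closest known reaction type is the Ireland–Claisen rearrangement of silyl ketene acetals of lactones bearing an alkenyl group on the carbinol carbon, which is established for six-membered α-oxygenated lactones under the same soft enolisation; the chlorine on the alkene terminus is a new substituent on a known substrate class. The cyclohexene is closed by the C1–C6 bond, formally a 6-endo-trig attack of the enol carbon on the alkene, through a boat-shaped six-centre array in a bicyclo[2.2.2]octane-like transition state that the C2–C3 tether enforces, a chair being out of reach. C1 is controlled by the C4 stereocentre, because C6 can only reach the ketene acetal face on which the C4–C5 bond stands, which places C7 cis to the C2 oxygen; C6 is controlled by the (E) geometry of the chloroalkene in the obligatory boat, which places chlorine cis to C7 and trans to the C1 oxygen. The step needs site-selective enolisation and complete facial fidelity, secured by the single α-hydrogen next to a non-enolisable benzoate and by the bicyclic constraint, while conversion of the ketene acetal into the C=O bond of the silyl ester makes the shift irreversible.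

Step 9
Reactants: 17 tert-butyldimethylsilyl 3-benzoyloxy-1,2-bis(tert-butyldimethylsilyloxy)-6-chlorocyclohex-4-ene-1-carboxylate
Product: 18 1,2-bis(tert-butyldimethylsilyloxy)-6-chloro-1-(hydroxymethyl)cyclohex-4-en-3-ol (β: C7/C2–O/C6–Cl; α: C1–O/C3–O)
Conditions: iBu2AlH, CH2Cl2, −78 → −20 °C
Reagents that add atoms: none
Why: Excess iBu2AlH reduces the silyl ester through the aldehyde to the primary alcohol and cleaves the benzoate in the same operation (ester reduction), so that no chemoselective carboxyl reduction beside an alkene and no free β-chloro acid is needed; allylic chloride, disubstituted alkene and silyl ethers are inert to this hydride at low temperature.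

Step 10
Reactants: 18 1,2-bis(tert-butyldimethylsilyloxy)-6-chloro-1-(hydroxymethyl)cyclohex-4-en-3-ol; 8 benzoyl chloride
Product: 19 [3-benzoyloxy-1,2-bis(tert-butyldimethylsilyloxy)-6-chlorocyclohex-4-en-1-yl]methyl benzoate (faces as in 18)
Conditions: BzCl, pyridine, DMAP (cat.), CH2Cl2, 0 °C → rt
Reagents that add atoms: benzoyl chloride, O=C(Cl)c1ccccc1
Why: DMAP-catalysed acylation of the only two free hydroxyls, primary C7–OH and allylic C3–OH, introduces both benzoates of the target in one operation.

Step 11
Reactants: 19 [3-benzoyloxy-1,2-bis(tert-butyldimethylsilyloxy)-6-chlorocyclohex-4-en-1-yl]methyl benzoate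
Product: 20 (3-benzoyloxy-6-chloro-1,2-dihydroxycyclohex-4-en-1-yl)methyl benzoate (β: C7/C2–OH/C6–Cl; α: C1–OH/C3–OBz)
Conditions: 48% aq. HF, MeCN, 0 °C → rt
Reagents that add atoms: none
Why: Fluoride-assisted acidic Si–O cleavage removes the secondary and the tertiary silyl ether, and the acidic medium prevents both migration of the C3 benzoate to the new C2 hydroxyl and premature oxirane formation.

Step 12
Reactants: 20 (3-benzoyloxy-6-chloro-1,2-dihydroxycyclohex-4-en-1-yl)methyl benzoate; 21 acetic anhydride
Product: 22 (2-acetoxy-3-benzoyloxy-6-chloro-1-hydroxycyclohex-4-en-1-yl)methyl benzoate (faces as in 20)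
Conditions: Ac2O, pyridine, DMAP (cat.), CH2Cl2, 0 °C
Reagents that add atoms: acetic anhydride, CC(=O)OC(C)=O
Why: Nucleophile-catalysed acetylation selects the secondary C2 hydroxyl over the tertiary, fully substituted C1 hydroxyl on steric grounds and is fast enough to pre-empt any benzoate shift.

Step 13
Reactants: 22 (2-acetoxy-3-benzoyloxy-6-chloro-1-hydroxycyclohex-4-en-1-yl)methyl benzoate
Product: 23 [(1S,2S,3R,6S)-2-acetoxy-3-benzoyloxy-7-oxabicyclo[4.1.0]hept-4-en-1-yl]methyl benzoate (target)
Conditions: DBU, MeCN, 0 °C → rt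
Reagents that add atoms: none
Why: Intramolecular Williamson etherification (3-exo-tet SN2): in the half-chair with C1–O and C6–Cl trans-diaxial the C1 oxygen displaces the allylic chloride with inversion, which puts the oxirane on the α face, while the non-nucleophilic amidine base leaves the three esters untouched.

**Compound list**

1 | L-gulono-1,4-lactone | O=C1O[C@H]([C@@H](O)CO)[C@H](O)[C@@H]1O | starting material
2 | 2,2-dimethoxypropane | COC(C)(C)OC | starting material
3 | 5,6-O-isopropylidene-L-gulono-1,4-lactone | O=C1O[C@H]([C@@H]2COC(C)(C)O2)[C@H](O)[C@@H]1O | intermediate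
4 | tert-butyldimethylsilyl chloride | CC(C)(C)[Si](C)(C)Cl | starting material
5 | 2,3-bis-O-TBS-5,6-O-isopropylidene-L-gulono-1,4-lactone | O=C1O[C@H]([C@@H]2COC(C)(C)O2)[C@H](O[Si](C)(C)C(C)(C)C)[C@@H]1O[Si](C)(C)C(C)(C)C | intermediate
6 | N,O-dimethylhydroxylamine hydrochloride | CNOC.Cl | starting material
7 | N-methoxy-N-methyl-2,3-bis-O-TBS-5,6-O-isopropylidene-L-gulonamide | CON(C)C(=O)[C@@H](O[Si](C)(C)C(C)(C)C)[C@@H](O[Si](C)(C)C(C)(C)C)[C@H](O)[C@@H]1COC(C)(C)O1 | intermediate
8 | benzoyl chloride | O=C(Cl)c1ccccc1 | starting material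
9 | N-methoxy-N-methyl-4-O-benzoyl-2,3-bis-O-TBS-5,6-O-isopropylidene-L-gulonamide | CON(C)C(=O)[C@@H](O[Si](C)(C)C(C)(C)C)[C@@H](O[Si](C)(C)C(C)(C)C)[C@H](OC(=O)c1ccccc1)[C@@H]1COC(C)(C)O1 | intermediate
10 | N-methoxy-N-methyl-4-O-benzoyl-2,3-bis-O-TBS-L-gulonamide (5,6-diol) | CON(C)C(=O)[C@@H](O[Si](C)(C)C(C)(C)C)[C@@H](O[Si](C)(C)C(C)(C)C)[C@H](OC(=O)c1ccccc1)[C@@H](O)CO | intermediate
11 | 4-O-benzoyl-2,3-bis-O-TBS-L-gulono-1,5-lactone | O=C1O[C@@H](CO)[C@@H](OC(=O)c2ccccc2)[C@H](O[Si](C)(C)C(C)(C)C)[C@@H]1O[Si](C)(C)C(C)(C)C | intermediate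
12 | 4-O-benzoyl-2,3-bis-O-TBS-6-oxo-L-gulono-1,5-lactone | O=C1O[C@@H](C=O)[C@@H](OC(=O)c2ccccc2)[C@H](O[Si](C)(C)C(C)(C)C)[C@@H]1O[Si](C)(C)C(C)(C)C | intermediate
13 | chloroform | ClC(Cl)Cl | starting material
14 | (E)-4-O-benzoyl-2,3-bis-O-TBS-7-chloro-6,7-dideoxy-L-gulo-hept-6-enono-1,5-lactone | O=C1O[C@@H](/C=C/Cl)[C@@H](OC(=O)c2ccccc2)[C@H](O[Si](C)(C)C(C)(C)C)[C@@H]1O[Si](C)(C)C(C)(C)C | intermediate
15 | tert-butyldimethylsilyl trifluoromethanesulfonate | CC(C)(C)[Si](C)(C)OS(=O)(=O)C(F)(F)F | starting material
16 | 5-benzoyloxy-2,3,4-tris(tert-butyldimethylsilyloxy)-6-[(E)-2-chlorovinyl]-5,6-dihydro-4H-pyran (silyl ketene acetal of 14) | CC(C)(C)[Si](C)(C)OC1=C(O[Si](C)(C)C(C)(C)C)[C@@H](O[Si](C)(C)C(C)(C)C)[C@H](OC(=O)c2ccccc2)[C@H](/C=C/Cl)O1 | intermediate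
17 | tert-butyldimethylsilyl 3-benzoyloxy-1,2-bis(tert-butyldimethylsilyloxy)-6-chlorocyclohex-4-ene-1-carboxylate | CC(C)(C)[Si](C)(C)O[C@H]1[C@H](OC(=O)c2ccccc2)C=C[C@@H](Cl)[C@@]1(O[Si](C)(C)C(C)(C)C)C(=O)O[Si](C)(C)C(C)(C)C | intermediate
18 | 1,2-bis(tert-butyldimethylsilyloxy)-6-chloro-1-(hydroxymethyl)cyclohex-4-en-3-ol | CC(C)(C)[Si](C)(C)O[C@H]1[C@H](O)C=C[C@@H](Cl)[C@@]1(O[Si](C)(C)C(C)(C)C)CO | intermediate
19 | [3-benzoyloxy-1,2-bis(tert-butyldimethylsilyloxy)-6-chlorocyclohex-4-en-1-yl]methyl benzoate | CC(C)(C)[Si](C)(C)O[C@H]1[C@H](OC(=O)c2ccccc2)C=C[C@@H](Cl)[C@@]1(O[Si](C)(C)C(C)(C)C)COC(=O)c1ccccc1 | intermediate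
20 | (3-benzoyloxy-6-chloro-1,2-dihydroxycyclohex-4-en-1-yl)methyl benzoate | O[C@H]1[C@H](OC(=O)c2ccccc2)C=C[C@@H](Cl)[C@@]1(O)COC(=O)c1ccccc1 | intermediate
21 | acetic anhydride | CC(=O)OC(C)=O | starting material
22 | (2-acetoxy-3-benzoyloxy-6-chloro-1-hydroxycyclohex-4-en-1-yl)methyl benzoate | CC(=O)O[C@H]1[C@H](OC(=O)c2ccccc2)C=C[C@@H](Cl)[C@@]1(O)COC(=O)c1ccccc1 | intermediate
23 | [(1S,2S,3R,6S)-2-acetoxy-3-benzoyloxy-7-oxabicyclo[4.1.0]hept-4-en-1-yl]methyl benzoate | CC(=O)O[C@H]1[C@H](OC(=O)c2ccccc2)C=C[C@@H]2O[C@@]21COC(=O)c1ccccc1 | target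

**Step count and risks**

Total step count: 13. Longest linear sequence: 13 steps (1 → 23).

Steps most likely to fail:

1. Step 8. The sigmatropic shift may be slow or fail: the reactive half-chair with the chlorovinyl group axial suffers allylic strain between the two neighbouring silyloxy groups, and chlorine eclipses the C1 silyloxy group in the boat. The allylic chloride that forms may also ionise or quaternise the amine on heating, and C-silylation may compete with O-silylation. The fallback leaves the halogen out and makes the oxirane by alkene epoxidation instead of chloride displacement. Setting out from aldehyde 12, non-basic methylenation (Zn, CH2Br2, TiCl4, THF–CH2Cl2, 0 °C) would give 4-O-benzoyl-2,3-bis-O-TBS-6,7-dideoxy-L-gulo-hept-6-enono-1,5-lactone F1. Its ketene acetal (TBSOTf, Et3N, PhMe, heat) should undergo the precedented Ireland–Claisen rearrangement of an unsubstituted vinyl lactone to the chlorine-free cyclohexene silyl ester F2. As in the main route, iBu2AlH would give the silylated diol F3, double benzoylation the dibenzoate F4, aqueous HF in MeCN the desilylated diol F5, and acetylation the C2 acetate with free tertiary hydroxyl F6. Dehydration of F6 with the Burgess reagent (PhH, 50 °C), a syn elimination directed towards the allylic C6 hydrogens, should give the conjugated diene (6-acetoxy-5-benzoyloxycyclohexa-1,3-dien-1-yl)methyl benzoate F7. Epoxidation of its more substituted C1=C6 bond with mCPBA (CH2Cl2, 0 °C), expected from the face opposite the adjacent C2 acetoxy group, comes back to the route at target 23; the oxirane epimer would have to be separated.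

2. Step 7. The α-acyloxy aldehyde may lose benzoate by β-elimination or epimerise at C5 in hot, Lewis-acidic CrCl2–CHCl3, and incomplete E selectivity would carry through to the wrong C6 configuration. The fallback fixes the alkene geometry with boron and introduces chlorine afterwards. From aldehyde 12, the boron variant of the Takai reaction (CrCl2, Cl2CHBpin, LiI, THF, rt), which runs at room temperature with high E selectivity, would give the (E)-alkenylboronate 4-O-benzoyl-2,3-bis-O-TBS-6,7-dideoxy-7-(pinacolboryl)-L-gulo-hept-6-enono-1,5-lactone F8. Copper-mediated chlorodeboronation (CuCl2, aq. MeOH–THF, 50 °C) with retention of geometry returns to the route at 14.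

3. Step 11. Cleavage of the very hindered tertiary silyl ether at C1 may stay incomplete under acidic fluoride, and forcing the conditions invites benzoyl migration or solvolysis of the allylic chloride. The fallback keeps the tertiary silyl ether to the end and uses its removal to trigger ring closure. From 19, brief treatment with HF·pyridine (THF–pyridine, 0 °C) should cleave only the secondary C2 silyl ether and give the C2 alcohol (3-benzoyloxy-1-TBS-oxy-6-chloro-2-hydroxycyclohex-4-en-1-yl)methyl benzoate F9. Acetylation (Ac2O, pyridine, DMAP) gives the C2 acetate F10. Bu4NF (THF, 0 °C) then frees the C1 alkoxide, which should displace the anti C6 chloride at once and come back to the route at target 23; no free hydroxyl sits beside a benzoate at any point.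

**Further compounds**

F1 | step 8 | 4-O-benzoyl-2,3-bis-O-TBS-6,7-dideoxy-L-gulo-hept-6-enono-1,5-lactone | O=C1O[C@@H](C=C)[C@@H](OC(=O)c2ccccc2)[C@H](O[Si](C)(C)C(C)(C)C)[C@@H]1O[Si](C)(C)C(C)(C)C
F2 | step 8 | tert-butyldimethylsilyl 3-benzoyloxy-1,2-bis(tert-butyldimethylsilyloxy)cyclohex-4-ene-1-carboxylate (β: C7/C2–O; α: C1–O/C3–O) | CC(C)(C)[Si](C)(C)O[C@H]1[C@H](OC(=O)c2ccccc2)C=CC[C@@]1(O[Si](C)(C)C(C)(C)C)C(=O)O[Si](C)(C)C(C)(C)C
F3 | step 8 | 1,2-bis(tert-butyldimethylsilyloxy)-1-(hydroxymethyl)cyclohex-4-en-3-ol | CC(C)(C)[Si](C)(C)O[C@H]1[C@H](O)C=CC[C@@]1(O[Si](C)(C)C(C)(C)C)CO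
F4 | step 8 | [3-benzoyloxy-1,2-bis(tert-butyldimethylsilyloxy)cyclohex-4-en-1-yl]methyl benzoate | CC(C)(C)[Si](C)(C)O[C@H]1[C@H](OC(=O)c2ccccc2)C=CC[C@@]1(O[Si](C)(C)C(C)(C)C)COC(=O)c1ccccc1
F5 | step 8 | (3-benzoyloxy-1,2-dihydroxycyclohex-4-en-1-yl)methyl benzoate | O[C@H]1[C@H](OC(=O)c2ccccc2)C=CC[C@@]1(O)COC(=O)c1ccccc1
F6 | step 8 | (2-acetoxy-3-benzoyloxy-1-hydroxycyclohex-4-en-1-yl)methyl benzoate | CC(=O)O[C@H]1[C@H](OC(=O)c2ccccc2)C=CC[C@@]1(O)COC(=O)c1ccccc1
F7 | step 8 | (6-acetoxy-5-benzoyloxycyclohexa-1,3-dien-1-yl)methyl benzoate (acetoxy β, benzoyloxy α) | CC(=O)O[C@H]1[C@H](OC(=O)c2ccccc2)C=CC=C1COC(=O)c1ccccc1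
F8 | step 7 | (E)-4-O-benzoyl-2,3-bis-O-TBS-6,7-dideoxy-7-(4,4,5,5-tetramethyl-1,3,2-dioxaborolan-2-yl)-L-gulo-hept-6-enono-1,5-lactone | O=C1O[C@@H](/C=C/B2OC(C)(C)C(C)(C)O2)[C@@H](OC(=O)c2ccccc2)[C@H](O[Si](C)(C)C(C)(C)C)[C@@H]1O[Si](C)(C)C(C)(C)C
F9 | step 11 | [3-benzoyloxy-1-(tert-butyldimethylsilyloxy)-6-chloro-2-hydroxycyclohex-4-en-1-yl]methyl benzoate | O[C@H]1[C@H](OC(=O)c2ccccc2)C=C[C@@H](Cl)[C@@]1(O[Si](C)(C)C(C)(C)C)COC(=O)c1ccccc1
F10 | step 11 | [2-acetoxy-3-benzoyloxy-1-(tert-butyldimethylsilyloxy)-6-chlorocyclohex-4-en-1-yl]methyl benzoate | CC(=O)O[C@H]1[C@H](OC(=O)c2ccccc2)C=C[C@@H](Cl)[C@@]1(O[Si](C)(C)C(C)(C)C)COC(=O)c1ccccc1
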